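**Retrosynthetic overview**

1. The trans-diaxial C1–OAc / C6–OH pair beside the C2=C3 bond of the cyclohexene is a ring-opened C1–C6 vinyl oxirane. This pair, with C1 allylic, is the feature that makes the key step possible; the last C–O bond is made by acetolysis of oxirane 21 at C1 with inversion.
2. Key disconnection C1–C6 (plus C1–O): an intramolecular sulfonium-ylide epoxy-annulation. C1 is made nucleophilic as an allylic sulfonium ylide and adds to the C6 aldehyde (two carbinol carbons joined by polarity reversal), so the cyclohexene ring and the oxirane form together.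
3. Chiral pool: L-tartaric acid. Its carbinol carbons become C5 and C4; its carboxyl carbons become C6 and the alkene carbon C3. A butane-2,3-diacetal (dioxane ring) holds O4/O5 trans-diequatorial and steers both new centres. The C2-symmetric diacid is differentiated by opening its cyclic anhydride with one molecule of allyl alcohol.
4. The (Z)-C2=C3 bond comes from ring-closing metathesis inside a temporary seven-membered lactone (C6 carboxyl–O–C1H2 allyl ester). C7 arrives as its benzoate from diazomethane and benzoic acid.
5. Ring order: dioxane (temporary) → cyclic anhydride (transient) → oxepinone (temporary, reduced open) → cyclohexene and oxirane together (key step) → oxirane opened by acetate; then acetal removal and regioselective C5 benzoylation.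

Key step: step 10

Remark: locants are those of the target ring and are used for all intermediates: C1 (OAc), C2=C3 (C3 bears C7H2OBz), C4 (OH), C5 (OBz), C6 (OH). In these locants the target is (1R,4S,5R,6S), which corresponds to natural (2R,3R)-tartrate.

**Route**

Step 1
Reactants: 1 dimethyl L-tartrate; 2 butane-2,3-dione
Product: 3 dimethyl (2R,3R,5R,6R)-5,6-dimethoxy-5,6-dimethyl-1,4-dioxane-2,3-dicarboxylate
Conditions: HC(OMe)3, CSA (cat.), MeOH, reflux
Reagents that add atoms: trimethyl orthoformate COC(OC)OC
Why: Acid-catalysed, thermodynamically controlled butane-2,3-diacetal formation on the threo diol should give the chair dioxane with both esters equatorial and both methoxy groups axial (anomeric effect), so the two new acetal centres are set by the tartrate centres and the diol is locked trans-diequatorial.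

Step 2
Reactants: 3 dimethyl diacetal diester
Product: 4 (2R,3R,5R,6R)-5,6-dimethoxy-5,6-dimethyl-1,4-dioxane-2,3-dicarboxylic acid
Conditions: LiOH·H2O (2.5 equiv), THF/H2O, 0 °C → rt; aq. HCl to pH 2, 0 °C
Reagents that add atoms: lithium hydroxide [Li+].[OH-]
Why: Saponification of the two activated α-alkoxy methyl esters by acyl–oxygen fission should leave the base-stable acetal alone, and the diequatorial carboxyl groups are the thermodynamic epimers, so the four stereocentres are kept.

Step 3
Reactants: 4 diacid; 5 allyl alcohol
Product: 7 (2R,3R,5R,6R)-3-(allyloxycarbonyl)-5,6-dimethoxy-5,6-dimethyl-1,4-dioxane-2-carboxylic acid (mono-allyl half-ester), via cyclic anhydride 6 (not isolated)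
Conditions: DCC (1.0 equiv), THF (0.05 M), 0 °C → rt; then 5 (1.1 equiv), DMAP (10 mol %), rt; urea filtered off
Reagents that add atoms: none
Why: Carbodiimide dehydration of the trans-diequatorial 1,2-diacid should give the trans-fused five-membered cyclic anhydride (as with trans-cyclohexane-1,2-dicarboxylic acid), and DMAP-catalysed alcoholysis of this C2-symmetric anhydride by allyl alcohol can give only one half-ester, because the two carbonyl groups are homotopic and ring opening uses up the anhydride; no stereocentre is touched.

Step 4
Reactants: 7 half-ester; 8 benzoic acid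
Product: 11 allyl 3-[2-(benzoyloxy)acetyl]-5,6-dimethoxy-5,6-dimethyl-1,4-dioxane-2-carboxylate, via mixed anhydride 9 (not isolated), via diazoketone 10 (not isolated)
Conditions: iBuOCOCl, N-methylmorpholine, THF, −15 °C; CH2N2, Et2O, 0 °C; N2 purge; then 8, Rh2(OAc)4 (1 mol %), CH2Cl2, rt
Reagents that add atoms: diazomethane C=[N+]=[N-]
Why: Arndt–Eistert-type acylation of diazomethane by the mixed anhydride gives the α-diazoketone, whose rhodium carbenoid should insert into the O–H bond of benzoic acid faster than it can reach the remote allyl group, so C7 enters already as its benzoate.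

Step 5
Reactants: 11 benzoyloxymethyl ketone
Product: 12 allyl 3-[3-(benzoyloxy)prop-1-en-2-yl]-5,6-dimethoxy-5,6-dimethyl-1,4-dioxane-2-carboxylate
Conditions: Zn, CH2Br2, TiCl4, THF/CH2Cl2, 0 °C → rt
Reagents that add atoms: dibromomethane BrCBr
Why: Takai–Lombardo methylenation uses a non-basic gem-dimetallic methylene reagent that should olefinate the ketone chemoselectively beside three esters without enolising or epimerising the α-alkoxy centre.

Step 6
Reactants: 12 diene
Product: 13 dioxane-fused seven-membered lactone (4,7-dihydro-3H-oxepin-2-one ring: C6 carbonyl–O–C1H2–C2H=C3(CH2OBz)–C4–C5)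
Conditions: second-generation Hoveyda–Grubbs catalyst RuCl2(H2IMes)(=CH-C6H4-2-OiPr) (5 mol %), PhMe (2 mM), 80 °C
Reagents that add atoms: none
Why: Ring-closing olefin metathesis between the allyl ester and the 1,1-disubstituted alkene, helped by the gauche (diequatorial) placement of the two arms on the dioxane chair, should close the lactone, and the ring forces the new trisubstituted C2=C3 bond to be Z (C1 cis to C4), as the six-ring closure requires.

Step 7
Reactants: 13 lactone
Product: 14 (Z)-4-hydroxy-2-[3-(hydroxymethyl)-5,6-dimethoxy-5,6-dimethyl-1,4-dioxan-2-yl]but-2-en-1-yl benzoate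
Conditions: NaBH4, EtOH, 0 °C
Reagents that add atoms: none
Why: Borohydride reduction of an α-alkoxy-activated lactone (as for tartrate esters) should be much faster than attack on the unactivated benzoate and releases the C1 allylic alcohol and the C6 primary alcohol with the alkene geometry retained.

Step 8
Reactants: 14 diol
Product: 15 (Z)-4-bromo-2-[3-(hydroxymethyl)-5,6-dimethoxy-5,6-dimethyl-1,4-dioxan-2-yl]but-2-en-1-yl benzoate
Conditions: NBS, Me2S, CH2Cl2, −20 → 0 °C
Reagents that add atoms: N-bromosuccinimide BrN1C(=O)CCC1=O
Why: In the Corey–Kim halogenation both hydroxyls form alkoxysulfonium salts, but only the allylic one is displaced by bromide (SN2) under these neutral conditions, while the saturated one is returned as the alcohol on work-up.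

Step 9
Reactants: 15 bromo alcohol
Product: 16 (Z)-4-bromo-2-(3-formyl-5,6-dimethoxy-5,6-dimethyl-1,4-dioxan-2-yl)but-2-en-1-yl benzoate
Conditions: Dess–Martin periodinane, CH2Cl2, 0 °C → rt
Reagents that add atoms: none
Why: Dess–Martin oxidation should convert the remaining primary alcohol into the aldehyde without touching the allylic bromide or epimerising the α-alkoxy centre (which is in any case the equatorial, thermodynamic epimer).

Step 10
Reactants: 16 bromo aldehyde; 17 tetrahydrothiophene
Product: 21 vinyl oxirane (C1–C6 epoxide cis to O5; O4/O5 diacetal; C3–CH2OBz), via sulfonium bromide 18 (not isolated), via sulfonium ylide 19 (not isolated), via betaine 20 (not isolated)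
Conditions: 17 (2 equiv), MeCN, rt; then dilution to 5 mM, Cs2CO3 (2 equiv), 0 °C → rt
Reagents that add atoms: none
Why: S-Alkylation of tetrahydrothiophene by the allylic bromide gives salt 18, carbonate deprotonates it at C1 to the allyl-stabilised ylide 19, this now nucleophilic C1 adds to the C6 aldehyde, and the alkoxide of betaine 20 displaces the sulfide from C1 (intramolecular Corey–Chaykovsky epoxidation; closest known type: epoxide-forming cyclisations of ω-oxoalkyl sulfonium salts and sulfonium-ylide annulations onto tethered carbonyls). The carbocycle closes 6-exo-trig onto the carbonyl, trans-fused to the dioxane chair like a trans-decalin, and the oxirane then closes 3-exo-tet. C6 should be set by a Felkin–Anh-type transition state in which the equatorial C5–O bond is antiperiplanar to the forming C1–C6 bond and the carbonyl oxygen is axial, that is cis to O5. C1 is set by the stereoelectronic demand for an antiperiplanar (trans-diaxial) O–C6–C1–S array in the locked ring, so only betaine 20 can close while the other betaines should revert to ylide and aldehyde. The step needs chemoselectivity (ylide at C1 rather than aldehyde enolisation or deprotonation in the thiolane ring), regioselectivity (attack through C1, not through C3, which would give a four-membered ring) and cyclisation over oligomerisation; the acidic allylic sulfonium C–H, the mild heterogeneous base, high dilution and the Z-alkene fixed in step 6 secure these. In one operation it should deliver the C1–C6 bond, the carbocycle, two stereocentres and an oxirane that tells the two oxygens apart.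

Step 11
Reactants: 21 vinyl oxirane
Product: 22 C1 acetate C6 alcohol (O4/O5 still as the diacetal)
Conditions: AcOH, NaOAc (cat.), 50 °C
Reagents that add atoms: acetic acid CC(=O)O
Why: Buffered acetolysis opens the vinyl oxirane by SN2 attack at the allylic C1 with inversion; allylic activation and the trans-diaxial (Fürst–Plattner) rule in the locked half-chair point to the same carbon, giving the C1 acetate anti to the C6 hydroxyl, the pattern presumably formed in nature from an epoxide precursor.

Step 12
Reactants: 22 diacetal-protected acetate
Product: 23 triol (C1–OAc, C7–OBz, free OH at C4, C5 and C6)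
Conditions: TFA/H2O (9:1), 0 °C → rt, short reaction time
Reagents that add atoms: none
Why: Acid hydrolysis of the butane-2,3-diacetal frees the 4,5-diol, and a short cold treatment should spare the esters, since acyl migration is slow under acid and ionisation of the allylic acetate is held back by the low temperature.

Step 13
Reactants: 23 triol
Product: 24 target, (1R,4S,5R,6S)-5-benzoyloxy-3-(benzoyloxymethyl)-4,6-dihydroxycyclohex-2-en-1-yl acetate
Conditions: BzCl (1.1 equiv), Ph2BOCH2CH2NH2 (10 mol %), iPr2NEt, MeCN, rt
Reagents that add atoms: benzoyl chloride O=C(Cl)c1ccccc1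
Why: Borinic-acid-catalysed regioselective acylation binds the cis C5/C6 diol as a tetracoordinate borinate and should acylate the C5 oxygen (the counterpart of O-3 in manno-configured pyranosides), because the C6 oxygen is deactivated by the vicinal acetoxy group and the trans C4 hydroxyl is not bound.

**Compound list**

1 | dimethyl L-tartrate, dimethyl (2R,3R)-2,3-dihydroxybutanedioate | COC(=O)[C@H](O)[C@@H](O)C(=O)OC | starting material
2 | butane-2,3-dione | CC(=O)C(C)=O | starting material
3 | dimethyl (2R,3R,5R,6R)-5,6-dimethoxy-5,6-dimethyl-1,4-dioxane-2,3-dicarboxylate (esters equatorial, methoxy groups axial) | COC(=O)[C@@H]1O[C@@](C)(OC)[C@](C)(OC)O[C@H]1C(=O)OC | intermediate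
4 | (2R,3R,5R,6R)-5,6-dimethoxy-5,6-dimethyl-1,4-dioxane-2,3-dicarboxylic acid | OC(=O)[C@@H]1O[C@@](C)(OC)[C@](C)(OC)O[C@H]1C(=O)O | intermediate
5 | allyl alcohol | C=CCO | starting material
6 | cyclic anhydride of 4 (oxolane-2,5-dione trans-fused to the dioxane, ring centres as in 3) | O=C3OC(=O)[C@@H]1O[C@@](C)(OC)[C@](C)(OC)O[C@H]13 | intermediate
7 | mono-allyl half-ester, (2R,3R,5R,6R)-3-(allyloxycarbonyl)-5,6-dimethoxy-5,6-dimethyl-1,4-dioxane-2-carboxylic acid | C=CCOC(=O)[C@@H]1O[C@@](C)(OC)[C@](C)(OC)O[C@H]1C(=O)O | intermediate
8 | benzoic acid | OC(=O)c1ccccc1 | starting material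
9 | mixed isobutyl carbonic anhydride of 7 (formed with isobutyl chloroformate) | C=CCOC(=O)[C@@H]1O[C@@](C)(OC)[C@](C)(OC)O[C@H]1C(=O)OC(=O)OCC(C)C | intermediate
10 | α-diazoketone from 9 | C=CCOC(=O)[C@@H]1O[C@@](C)(OC)[C@](C)(OC)O[C@H]1C(=O)C=[N+]=[N-] | intermediate
11 | allyl 3-[2-(benzoyloxy)acetyl]-5,6-dimethoxy-5,6-dimethyl-1,4-dioxane-2-carboxylate (ring centres as in 3) | C=CCOC(=O)[C@@H]1O[C@@](C)(OC)[C@](C)(OC)O[C@H]1C(=O)COC(=O)c2ccccc2 | intermediate
12 | allyl 3-[3-(benzoyloxy)prop-1-en-2-yl]-5,6-dimethoxy-5,6-dimethyl-1,4-dioxane-2-carboxylate | C=CCOC(=O)[C@@H]1O[C@@](C)(OC)[C@](C)(OC)O[C@H]1C(=C)COC(=O)c2ccccc2 | intermediate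
13 | dioxane-fused seven-membered lactone, trans ring fusion, endocyclic Z C2=C3 carrying CH2OBz on C3 | O=C3OCC=C(COC(=O)c2ccccc2)[C@@H]1O[C@@](C)(OC)[C@](C)(OC)O[C@H]13 | intermediate
14 | (Z)-diol: C1H2OH cis to C4 on the alkene, C6H2OH on the dioxane, C7–OBz | OC[C@@H]1O[C@@](C)(OC)[C@](C)(OC)O[C@H]1/C(COC(=O)c2ccccc2)=C\CO | intermediate
15 | (Z)-allylic bromide (C1–Br), C6 primary alcohol | OC[C@@H]1O[C@@](C)(OC)[C@](C)(OC)O[C@H]1/C(COC(=O)c2ccccc2)=C\CBr | intermediate
16 | (Z)-allylic bromide, C6 aldehyde | O=C[C@@H]1O[C@@](C)(OC)[C@](C)(OC)O[C@H]1/C(COC(=O)c2ccccc2)=C\CBr | intermediate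
17 | tetrahydrothiophene | C1CCSC1 | starting material
18 | S-allylic tetrahydrothiophenium bromide of 16 | O=C[C@@H]1O[C@@](C)(OC)[C@](C)(OC)O[C@H]1/C(COC(=O)c2ccccc2)=C\C[S+]1CCCC1.[Br-] | intermediate
19 | sulfonium ylide (carbanion at C1) | O=C[C@@H]1O[C@@](C)(OC)[C@](C)(OC)O[C@H]1/C(COC(=O)c2ccccc2)=C\[CH-][S+]1CCCC1 | intermediate
20 | betaine: cyclohexene with axial C6–O(−) cis to O5 and pseudo-axial C1–S(+) anti to it | C1CC[S+](C1)[C@@H]2C=C(COC(=O)c3ccccc3)[C@@H]4O[C@@](C)(OC)[C@](C)(OC)O[C@H]4[C@H]2[O-] | intermediate
21 | vinyl oxirane: C1–C6 epoxide on the face of O5, anti to O4; O4/O5 as diacetal | [C@H]12C=C(COC(=O)c5ccccc5)[C@@H]3O[C@@](C)(OC)[C@](C)(OC)O[C@H]3[C@H]1O2 | intermediate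
22 | C1 acetate (anti to O6), C6 alcohol (syn to O5), O4/O5 as diacetal | CC(=O)O[C@@H]1C=C(COC(=O)c2ccccc2)[C@@H]3O[C@@](C)(OC)[C@](C)(OC)O[C@H]3[C@H]1O | intermediate
23 | triol: C1–OAc, C7–OBz, free OH at C4, C5, C6 (O1 anti to O6, O6 syn to O5, O5 anti to O4) | CC(=O)O[C@@H]1C=C(COC(=O)c2ccccc2)[C@H](O)[C@@H](O)[C@H]1O | intermediate
24 | (1R,4S,5R,6S)-5-benzoyloxy-3-(benzoyloxymethyl)-4,6-dihydroxycyclohex-2-en-1-yl acetate | CC(=O)O[C@@H]1C=C(COC(=O)c2ccccc2)[C@H](O)[C@@H](OC(=O)c2ccccc2)[C@H]1O | target

**Summary**

Total step count: 13. Longest linear sequence: 13 steps (from 1).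

**Steps most likely to fail, with fallbacks**

Step 10. The ylide may not form cleanly: the aldehyde may enolise or β-eliminate, the thiolane ring may be deprotonated and undergo a [2,3]-shift, or betaines that cannot reach the antiperiplanar geometry may drift into side reactions. The fallback joins the same two carbons by radical (pinacol) coupling and sets out from diol 14. Swern oxidation of both primary alcohols should give the (Z)-enal aldehyde, dialdehyde F1. Intramolecular pinacol coupling with trivalent titanium (Cp2TiCl2, Zn, THF), in which the two bulky titanoxy groups stay anti on the locked ring, should give the trans-diaxial 1,6-diol F2. Cyclodehydration under Mitsunobu conditions (PPh3, DIAD), with the allylic C1–O bond displaced by the C6 oxygen, comes back to the route at oxirane 21.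

Step 6. The s-trans preference of the ester and the hindered 1,1-disubstituted olefin may slow ring closure until oligomerisation or catalyst decay takes over. The fallback is a ring-closing carbonyl olefination that sets out from ketone 11 and leaves out 12. Stoichiometric Mo(=CHCMe2Ph)(=N-2,6-iPr2C6H3)[OCMe(CF3)2]2 in benzene should metathesise with the allyl ester terminus, and the new alkylidene should olefinate the ketone intramolecularly, so the hindered alkene never has to be engaged. It comes back to the route at lactone 13 and makes no compound outside the list (entry F0).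

Step 13. Acylation may occur at the wrong hydroxyl (C6 or C4), go too far, or be followed by base-induced acyl migration. The wrong hydroxyl is most likely if the triol reacts through the flipped half-chair, in which the C4 hydroxyl is pseudoaxial (free of allylic strain with the C3 substituent), C5–O is axial and C6–O is equatorial. The fallback is an orthoester route that sets out from triol 23. Trimethyl orthobenzoate with CSA in MeCN should bridge only the cis C5/C6 diol to give the cyclic orthobenzoate F3. Mild aqueous acetic acid then opens it to a hydroxy benzoate within that pair, placing the ester on the axial oxygen, which is complementary to borinate catalysis. It comes back to the route at 24 when C5–O is the axial oxygen of the reacting conformer, which is the case in which the borinate method would fail.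

**Further compounds**

F1 | step 10 | dialdehyde: (Z)-enal at C1 and C6 aldehyde on the diacetal | O=C[C@@H]1O[C@@](C)(OC)[C@](C)(OC)O[C@H]1/C(COC(=O)c2ccccc2)=C\C=O
F2 | step 10 | trans-diaxial 1,6-diol (C1–OH anti to C6–OH, C6–OH syn to O5), O4/O5 as diacetal | O[C@@H]1C=C(COC(=O)c2ccccc2)[C@@H]3O[C@@](C)(OC)[C@](C)(OC)O[C@H]3[C@H]1O
F0 | step 6 | none | none
F3 | step 13 | cyclic 5,6-orthobenzoate (methyl orthoester) of triol 23 | CC(=O)O[C@@H]1C=C(COC(=O)c2ccccc2)[C@H](O)[C@H]3OC(OC)(c4ccccc4)O[C@@H]13
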